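**Plan**

- Retrosynthesis: C1–C2 and O–C10 are cut together, which opens the 3(2H)-furanone and the ten-membered carbocycle to seco keto acid 19. Then follow the C8 angelate, the C7–C8 bond (allylstannane 9 + aldehyde 13), the C3 acetyl group (masked as an alkenyl iodide) and the butenolide C7=C11 bond (metathesis).
- Enabling feature: the ring oxygen and C2 of the furanone are the O and C termini of the enolate of a C3 methyl ketone, and C1/C10 form an α-chloro acyl unit (a 1,2-dielectrophile). The Z C4=C5 alkene and the trans γ-lactone hold the two chain ends on one side.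
- Ring order forward: butenolide (step 5), then α-methylene-γ-lactone with the C7–C8 bond (step 9), then ten-membered carbocycle and furanone together (step 12).
- Stereochemistry: C6 from a Sharpless kinetic resolution; C7 and C8 from an open-transition-state allylation (anti to the C6 substituent, 7,8-syn); C10 from ring-controlled closure of a planar oxyallyl intermediate, so both C10 epimers converge. Z C4=C5 comes from trans-hydroalumination–iodination and the angelate from angelic acid.

Key step: step 12

Remark: germacrane numbering (C1–C15, lactone carbons C11–C13) is used for the target and late intermediates. Aldehyde 13 is used as the racemate because its C10 centre is re-formed in step 12; compounds 14–21 are therefore carried as mixtures of C10 epimers.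

**Route**

Step 1
Reactants: 1 acrolein; 2 prop-1-yn-1-ylmagnesium bromide
Product: 3 rac-hex-1-en-4-yn-3-ol
Conditions: THF, −78 → 0 °C; sat. aq NH4Cl
Reagents that add atoms: none
Why: 1,2-addition of the alkynyl Grignard reagent to the enal carbonyl at low temperature should give the racemic secondary alcohol, whose configuration is settled in step 3.

Step 2
Reactants: 3 rac-hex-1-en-4-yn-3-ol
Product: 4 rac-(4Z)-5-iodohexa-1,4-dien-3-ol
Conditions: NaAlH2(OCH2CH2OCH3)2, THF, 0 → 23 °C; EtOAc; then I2, −78 → 0 °C
Reagents that add atoms: iodine, II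
Why: hydroxyl-directed trans-hydroalumination of the propargylic alcohol places aluminium on the distal alkyne carbon, and iodinolysis with retention should give the Z iodoalkene with iodine cis to the carbinol carbon, which fixes the later C4=C5 geometry.

Step 3
Reactants: 4 rac-(4Z)-5-iodohexa-1,4-dien-3-ol
Product: 5 (3S,4Z)-5-iodohexa-1,4-dien-3-ol
Conditions: Ti(Oi-Pr)4 (10 mol %), L-(+)-diisopropyl tartrate (15 mol %), t-BuOOH (0.6 equiv), 4 Å MS, CH2Cl2, −20 °C
Reagents that add atoms: none
Why: Sharpless kinetic resolution, in which the L-(+)-tartrate catalyst should epoxidise the vinyl group of the (R)-enantiomer much faster (the Z iodoalkene is deactivated), so that (S)-5, the source of C6, is recovered.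

Step 4
Reactants: 5 (3S,4Z)-5-iodohexa-1,4-dien-3-ol; 6 2-(bromomethyl)prop-2-enoic acid
Product: 7 (3S,4Z)-5-iodohexa-1,4-dien-3-yl 2-(bromomethyl)prop-2-enoate
Conditions: DCC, DMAP (5 mol %), CH2Cl2, 0 °C
Reagents that add atoms: none
Why: Steglich esterification of the secondary alcohol at 0 °C should leave the allylic bromide untouched and retain the configuration at C6.

Step 5
Reactants: 7 (3S,4Z)-5-iodohexa-1,4-dien-3-yl 2-(bromomethyl)prop-2-enoate
Product: 8 (5S)-3-(bromomethyl)-5-[(1Z)-2-iodoprop-1-en-1-yl]furan-2(5H)-one
Conditions: second-generation Grubbs catalyst (5 mol %), CH2Cl2 (5 mM), 40 °C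
Reagents that add atoms: none
Why: ring-closing metathesis between the vinyl group and the 1,1-disubstituted acrylate should close the five-membered butenolide with loss of ethene, the trisubstituted iodoalkene being inert.

Step 6
Reactants: 8 (5S)-3-(bromomethyl)-5-[(1Z)-2-iodoprop-1-en-1-yl]furan-2(5H)-one
Product: 9 (5S)-5-[(1Z)-2-iodoprop-1-en-1-yl]-3-[(tributylstannyl)methyl]furan-2(5H)-one
Conditions: Zn dust, Bu3SnCl, THF/sat. aq NH4Cl, 23 °C
Reagents that add atoms: tributyltin chloride, CCCC[Sn](Cl)(CCCC)CCCC
Why: zinc insertion into the allylic bromide and trapping of the allylzinc by Bu3SnCl (aqueous Barbier-type allylstannation) should give the primary, lactone-conjugated allylstannane as the thermodynamic regioisomer.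

Step 7
Reactants: 10 tert-butyl 2-chloropropanoate; 11 allyl bromide
Product: 12 tert-butyl 2-chloro-2-methylpent-4-enoate (racemic)
Conditions: LiN(i-Pr)2, THF/DMPU, −78 °C; then 11, −78 → −40 °C
Reagents that add atoms: none
Why: alkylation of the lithium enolate of the α-chloro ester should build the quaternary C10 centre, racemic because this centre is re-formed in step 12.

Step 8
Reactants: 12 tert-butyl 2-chloro-2-methylpent-4-enoate
Product: 13 tert-butyl 2-chloro-2-methyl-4-oxobutanoate (racemic)
Conditions: O3, CH2Cl2, −78 °C; then PPh3, −78 → 23 °C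
Reagents that add atoms: ozone, [O-][O+]=O
Why: ozonolysis with reductive work-up cleaves the terminal alkene to the C8 aldehyde under neutral conditions that spare the elimination-prone β-chloro aldehyde.

Step 9
Reactants: 9 (5S)-5-[(1Z)-2-iodoprop-1-en-1-yl]-3-[(tributylstannyl)methyl]furan-2(5H)-one; 13 tert-butyl 2-chloro-2-methyl-4-oxobutanoate
Product: 14 tert-butyl (4R)-2-chloro-4-hydroxy-4-[(2S,3R)-2-[(1Z)-2-iodoprop-1-en-1-yl]-4-methylidene-5-oxooxolan-3-yl]-2-methylbutanoate (both epimers at C2 of the butanoate)
Conditions: BF3·OEt2, CH2Cl2, −78 °C; sat. aq NaHCO3 at −78 °C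
Reagents that add atoms: none
Why: BF3-promoted SE2′ addition of the allylstannane to the aldehyde through an open antiperiplanar transition state, in which attack on C7 anti to the C6 alkenyl group should give the 6,7-trans lactone and the aldehyde substituent gauche to H-7 should give the 7,8-syn (8R) alcohol, the allyl transposition creating the exocyclic methylene.

Step 10
Reactants: 14 the (8R)-hydroxy lactone of step 9; 15 angelic acid
Product: 16 tert-butyl (4R)-2-chloro-4-[(2S,3R)-2-[(1Z)-2-iodoprop-1-en-1-yl]-4-methylidene-5-oxooxolan-3-yl]-2-methyl-4-{[(2Z)-2-methylbut-2-enoyl]oxy}butanoate (C2 epimers)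
Conditions: 15, 2,4,6-trichlorobenzoyl chloride, Et3N, toluene, 23 °C; then 14, 80 °C
Reagents that add atoms: none
Why: Yamaguchi esterification through the mixed 2,4,6-trichlorobenzoic anhydride without a nucleophilic catalyst should acylate O8 with retention and without Z to E isomerisation of the angelate.

Step 11
Reactants: 16 the angelate iodide of step 10; 17 tributyl(1-ethoxyvinyl)stannane
Product: 19 (4R)-2-chloro-2-methyl-4-{[(2Z)-2-methylbut-2-enoyl]oxy}-4-[(2R,3R)-4-methylidene-2-[(1Z)-2-methyl-3-oxobut-1-en-1-yl]-5-oxooxolan-3-yl]butanoic acid (C2 epimers), via ethoxydiene tert-butyl ester 18 (not isolated)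
Conditions: Pd2(dba)3 (5 mol %), AsPh3, CuI, THF, 45 °C; then CF3CO2H/H2O/CH2Cl2, 0 → 23 °C
Reagents that add atoms: water, O
Why: Stille coupling of the alkenyl iodide proceeds with retention of the Z geometry, and aqueous trifluoroacetic acid should then hydrolyse the enol ether to the methyl ketone and cleave the tert-butyl ester in the same flask.

Step 12
Reactants: 19 the seco keto acid of step 11
Product: 22 15-deoxybudlein A, via acid chloride 20 (not isolated), via chloro diketone macrocycle 21 (not isolated)
Conditions: 1-chloro-N,N,2-trimethylprop-1-en-1-amine, CH2Cl2, 0 °C; then syringe-pump addition to MgBr2·OEt2, i-Pr2NEt, CH2Cl2 (final ca. 1 mM), 23 → 40 °C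
Reagents that add atoms: none
Why: Proposed new method: soft enolisation (Mg-bound ketone, hindered amine) gives the cross-conjugated magnesium enolate of the C3 methyl ketone, whose carbon terminus C2 acylates the tethered C1 acid chloride to the ten-membered 1,3-diketonate 21; this enolate then expels the tertiary C10 chloride (Favorskii-type ionisation to a planar 2-oxyallyl cation, assisted by the magnesium salt) and the C3 oxygen closes onto C10, so that C2–C1 and O–C10 form in one flask. The closest known reactions are the intermolecular MgBr2·OEt2/amine C-acylation of methyl ketones with acid chlorides to 1,3-diketones and the base-induced cyclisation of α'-halo-1,3-diketones (or the one-pot enolate plus α-haloacyl halide annulation) to 2,2-disubstituted 3(2H)-furanones; their union as a medium-ring closure is new. The carbocycle closes by a 10-exo-trig addition–elimination at C1, helped by the Z C4=C5 alkene, the trans-fused lactone and the gem-disubstituted C10; the furanone closes by five-membered oxa-cyclisation of the acyl-oxyallyl cation (formally 5-exo-tet at C10). C10 is the only new stereocentre: it passes through the planar cation, so both C10 epimers of 20 converge, and the C4–C9 bridge with its 6R,7R,8R centres is expected to allow the O-attack only from the face that gives the natural 10R bicycle. The step needs C- over O-acylation (magnesium chelate), enolisation only at the C2 methyl group (no other soft-enolisable site, and the acid chloride has no α-hydrogen), cyclisation over oligomerisation (high dilution, slow addition) and O-closure over E2 loss of HCl (intramolecular five-ring closure, hindered base).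

**Compound list**

1 | acrolein | C=CC=O | starting material
2 | prop-1-yn-1-ylmagnesium bromide | CC#C[Mg]Br | starting material
3 | rac-hex-1-en-4-yn-3-ol | C=CC(O)C#CC | intermediate
4 | rac-(4Z)-5-iodohexa-1,4-dien-3-ol | C=CC(O)/C=C(/C)I | intermediate
5 | (3S,4Z)-5-iodohexa-1,4-dien-3-ol | C=C[C@H](O)/C=C(/C)I | intermediate
6 | 2-(bromomethyl)prop-2-enoic acid | C=C(CBr)C(=O)O | starting material
7 | (3S,4Z)-5-iodohexa-1,4-dien-3-yl 2-(bromomethyl)prop-2-enoate | C=C(CBr)C(=O)O[C@@H](C=C)/C=C(/C)I | intermediate
8 | (5S)-3-(bromomethyl)-5-[(1Z)-2-iodoprop-1-en-1-yl]furan-2(5H)-one | O=C1O[C@@H](C=C1CBr)/C=C(/C)I | intermediate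
9 | (5S)-5-[(1Z)-2-iodoprop-1-en-1-yl]-3-[(tributylstannyl)methyl]furan-2(5H)-one | O=C1O[C@@H](C=C1C[Sn](CCCC)(CCCC)CCCC)/C=C(/C)I | intermediate
10 | tert-butyl 2-chloropropanoate (racemic) | CC(Cl)C(=O)OC(C)(C)C | starting material
11 | allyl bromide | C=CCBr | starting material
12 | tert-butyl 2-chloro-2-methylpent-4-enoate (racemic) | C=CCC(C)(Cl)C(=O)OC(C)(C)C | intermediate
13 | tert-butyl 2-chloro-2-methyl-4-oxobutanoate (racemic) | O=CCC(C)(Cl)C(=O)OC(C)(C)C | intermediate
14 | tert-butyl (4R)-2-chloro-4-hydroxy-4-[(2S,3R)-2-[(1Z)-2-iodoprop-1-en-1-yl]-4-methylidene-5-oxooxolan-3-yl]-2-methylbutanoate (C2 epimers) | C=C1C(=O)O[C@H](/C=C(/C)I)[C@H]1[C@H](O)CC(C)(Cl)C(=O)OC(C)(C)C | intermediate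
15 | angelic acid, (2Z)-2-methylbut-2-enoic acid | C/C=C(/C)C(=O)O | starting material
16 | tert-butyl (4R)-2-chloro-4-[(2S,3R)-2-[(1Z)-2-iodoprop-1-en-1-yl]-4-methylidene-5-oxooxolan-3-yl]-2-methyl-4-{[(2Z)-2-methylbut-2-enoyl]oxy}butanoate (C2 epimers) | C=C1C(=O)O[C@H](/C=C(/C)I)[C@H]1[C@H](OC(=O)/C(C)=C\C)CC(C)(Cl)C(=O)OC(C)(C)C | intermediate
17 | tributyl(1-ethoxyvinyl)stannane | C=C(OCC)[Sn](CCCC)(CCCC)CCCC | starting material
18 | tert-butyl (4R)-2-chloro-4-[(2R,3R)-2-[(1Z)-3-ethoxy-2-methylbuta-1,3-dien-1-yl]-4-methylidene-5-oxooxolan-3-yl]-2-methyl-4-{[(2Z)-2-methylbut-2-enoyl]oxy}butanoate (C2 epimers) | C=C1C(=O)O[C@H](/C=C(/C)C(=C)OCC)[C@H]1[C@H](OC(=O)/C(C)=C\C)CC(C)(Cl)C(=O)OC(C)(C)C | intermediate (not isolated)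
19 | (4R)-2-chloro-2-methyl-4-{[(2Z)-2-methylbut-2-enoyl]oxy}-4-[(2R,3R)-4-methylidene-2-[(1Z)-2-methyl-3-oxobut-1-en-1-yl]-5-oxooxolan-3-yl]butanoic acid (C2 epimers) | C=C1C(=O)O[C@H](/C=C(/C)C(C)=O)[C@H]1[C@H](OC(=O)/C(C)=C\C)CC(C)(Cl)C(=O)O | intermediate
20 | acid chloride of 19 (C2 epimers) | C=C1C(=O)O[C@H](/C=C(/C)C(C)=O)[C@H]1[C@H](OC(=O)/C(C)=C\C)CC(C)(Cl)C(Cl)=O | intermediate (not isolated)
21 | (4Z,6R,7R,8R)-8-angeloyloxy-10-chloro-1,3-dioxogermacra-4,11(13)-dien-12,6-olide (C10 epimers; ten-membered α'-chloro-1,3-diketone) | C=C1C(=O)O[C@@H]2/C=C(/C)C(=O)CC(=O)C(C)(Cl)C[C@@H](OC(=O)/C(C)=C\C)[C@@H]12 | intermediate (not isolated)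
22 | 15-deoxybudlein A, (4Z,6R,7R,8R,10R)-8-angeloyloxy-3,10-epoxy-1-oxogermacra-2,4,11(13)-trien-12,6-olide | C=C1C(=O)O[C@@H]2/C=C(/C)C3=CC(=O)[C@@](C)(C[C@@H](OC(=O)/C(C)=C\C)[C@@H]12)O3 | target

**Step count and risks**

Total step count: 12. Longest linear sequence: 10 (steps 1–6 and 9–12).

Steps most likely to fail:

1. Step 12 (Proposed new method). Intermolecular acylation or O-acylation may outrun the ten-membered C-acylation, the chelated diketonate may ionise slowly, and the facial selectivity of the O–C10 closure may be poor. Fallback with known reactions, in which the ring is closed by an aldol addition and the stages are isolated: it sets out from 19. Its acid chloride 20 is reduced with LiAlH(Ot-Bu)3 (THF, −78 °C) to keto aldehyde F1. TMSOTf/i-Pr2NEt (CH2Cl2, −78 °C, high dilution) converts the methyl ketone into its enol silane in the flask, and this adds to the non-enolisable, silyl-activated C1 aldehyde (intramolecular Mukaiyama aldol macrocyclisation) to give, after acidic work-up, the ten-membered hydroxy ketone F2. Dess–Martin oxidation then gives chloro diketone 21, now isolated, where the fallback rejoins the route, and DBU in MeCN closes the furanone to 22. This fallback answers the ring-closure risk only; the facial selectivity of the O–C10 closure is the same as in step 12.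

2. Step 9. The electron-poor allylstannane may attack slowly, the Lewis acid may induce lactonisation with loss of the tert-butyl group, or the syn selectivity may erode. Fallback with a closed transition state and later inversion: it sets out from 8 and 13. Zinc-mediated Barbier coupling (Zn, THF/sat. aq NH4Cl) through a chair transition state should give the 6,7-trans, 7,8-anti (8S) alcohol F3. Mitsunobu esterification with 15 (PPh3, DIAD, toluene, 0 → 23 °C) then inverts C8 and installs the angelate, returning to the route at 16. Because the C1 ester carbonyl could take part at the activated C8 centre, this order is kept as the fallback and not the main route.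

3. Step 6. The allylzinc may be protonated or dimerise before tin trapping, or the ring-stannylated regioisomer may form. Fallback through an allylsilane made by metathesis: it sets out from 5. Esterification with 2-[(trimethylsilyl)methyl]prop-2-enoic acid (DCC, DMAP cat.) gives ester F4 and ring-closing metathesis (second-generation Grubbs catalyst) gives allylsilane F5. TiCl4-promoted Hosomi–Sakurai addition of F5 to 13 (CH2Cl2, −78 °C, same open transition state) returns to the route at 14.

**Further compounds**

F1 | step 12 | (1R)-3-chloro-3-methyl-1-[(2R,3R)-4-methylidene-2-[(1Z)-2-methyl-3-oxobut-1-en-1-yl]-5-oxooxolan-3-yl]-4-oxobutyl (2Z)-2-methylbut-2-enoate (C3 epimers) | C=C1C(=O)O[C@H](/C=C(/C)C(C)=O)[C@H]1[C@H](OC(=O)/C(C)=C\C)CC(C)(Cl)C=O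
F2 | step 12 | (4Z,6R,7R,8R)-8-angeloyloxy-10-chloro-1-hydroxy-3-oxogermacra-4,11(13)-dien-12,6-olide (C1 and C10 epimers) | C=C1C(=O)O[C@@H]2/C=C(/C)C(=O)CC(O)C(C)(Cl)C[C@@H](OC(=O)/C(C)=C\C)[C@@H]12
F3 | step 9 | tert-butyl (4S)-2-chloro-4-hydroxy-4-[(2S,3R)-2-[(1Z)-2-iodoprop-1-en-1-yl]-4-methylidene-5-oxooxolan-3-yl]-2-methylbutanoate (C2 epimers) | C=C1C(=O)O[C@H](/C=C(/C)I)[C@H]1[C@@H](O)CC(C)(Cl)C(=O)OC(C)(C)C
F4 | step 6 | (3S,4Z)-5-iodohexa-1,4-dien-3-yl 2-[(trimethylsilyl)methyl]prop-2-enoate | C=C(C[Si](C)(C)C)C(=O)O[C@@H](C=C)/C=C(/C)I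
F5 | step 6 | (5S)-5-[(1Z)-2-iodoprop-1-en-1-yl]-3-[(trimethylsilyl)methyl]furan-2(5H)-one | O=C1O[C@@H](C=C1C[Si](C)(C)C)/C=C(/C)I
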